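**Plan**
- Retrosynthesis: the butenolide is cut off at C12–C13 (Suzuki) and C11=C12 (borylolefination of a C11 aldehyde), C18 at C4–C18 (methyl coupling of the C3 enol triflate). Ring B is then opened at C9–C10 and C5–C6 in one operation, and the acyclic donor at C8–C9.
- Enabling feature: ring B (C5–C10) has quaternary C9 next to the C10 methine and quaternary C5 next to the C6 carbinol. This is the imprint of a tertiary C9 radical adding to C10 of 2-methylcyclohexenone, followed by capture of a C6 aldehyde by the C5 enolate.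
- Forward: C6–C7–C8 from (S)-glycerate acetonide and C9/C11/C20 from 2-bromoallyl alcohol give aldehyde 11. Ring A enters intact as enone 12, ring B closes in step 9, then C18, the C11–C16 dienyl butenolide and the acetates follow.
- Stereochemistry: C7 from the chiral pool; C8 by Felkin–Anh addition to the methyl ketone; C9, C10, C5 and C6 in the annulation (C8 and the cis-fused ketal, then chair aldol closure); 11E from the chromium olefination.

Key step: step 9

Remark: clerodane numbering is used throughout; α is the face of the decalin that carries the C5 methyl (C19), β the opposite face.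

Step 1
Reactants: 1 2-bromoprop-2-en-1-ol
Product: 2 1-{[(2-bromoprop-2-en-1-yl)oxy]methyl}-4-methoxybenzene
Conditions: NaH, PMBCl, TBAI (cat.), THF, 0 °C to rt
Reagents that add atoms: 4-methoxybenzyl chloride COc1ccc(CCl)cc1
Why: Williamson etherification of the allylic alkoxide with a benzylic chloride; the vinyl bromide is inert under these conditions.

Step 2
Reactants: 3 methyl (4S)-2,2-dimethyl-1,3-dioxolane-4-carboxylate
Product: 4 (4S)-N-methoxy-N,2,2-trimethyl-1,3-dioxolane-4-carboxamide
Conditions: MeNHOMe·HCl, i-PrMgCl, THF, −20 °C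
Reagents that add atoms: N,O-dimethylhydroxylamine hydrochloride CNOC.Cl
Why: Weinreb amidation of the ester by the magnesium amide should proceed at low temperature without touching the α-alkoxy stereocenter (future C7).

Step 3
Reactants: 4 (4S)-N-methoxy-N,2,2-trimethyl-1,3-dioxolane-4-carboxamide
Product: 5 1-[(4S)-2,2-dimethyl-1,3-dioxolan-4-yl]ethan-1-one
Conditions: MeMgBr, THF, 0 °C
Reagents that add atoms: methylmagnesium bromide C[Mg]Br
Why: Weinreb ketone synthesis, in which the chelated tetrahedral intermediate stops at single addition, should give the methyl ketone (C8, C17) with C7 intact.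

Step 4
Reactants: 2 1-{[(2-bromoprop-2-en-1-yl)oxy]methyl}-4-methoxybenzene; 5 1-[(4S)-2,2-dimethyl-1,3-dioxolan-4-yl]ethan-1-one
Product: 7 (2R)-2-[(4S)-2,2-dimethyl-1,3-dioxolan-4-yl]-3-{[(4-methoxybenzyl)oxy]methyl}but-3-en-2-ol, via 2-lithioallyl PMB ether 6 (not isolated)
Conditions: t-BuLi (2 equiv), Et2O, −78 °C; then 5, THF, −78 °C
Reagents that add atoms: none
Why: Bromine–lithium exchange followed by carbonyl addition under polar Felkin–Anh control (ring C7–O bond anti to the incoming alkenyllithium, attack past H7) should set C8 as R, the erythro relationship to C7.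

Step 5
Reactants: 7 (2R)-2-[(4S)-2,2-dimethyl-1,3-dioxolan-4-yl]-3-{[(4-methoxybenzyl)oxy]methyl}but-3-en-2-ol
Product: 8 (2S,3R)-4-{[(4-methoxybenzyl)oxy]methyl}-3-methylpent-4-ene-1,2,3-triol
Conditions: AcOH/H2O 4:1, 35 °C
Reagents that add atoms: none
Why: Acid-catalysed acetonide hydrolysis is needed because the terminal ketal cannot be equilibrated to the more crowded internal one; the PMB ether and the tertiary allylic alcohol tolerate aqueous acetic acid.

Step 6
Reactants: 8 (2S,3R)-4-{[(4-methoxybenzyl)oxy]methyl}-3-methylpent-4-ene-1,2,3-triol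
Product: 9 (2S,3R)-4-{[(4-methoxybenzyl)oxy]methyl}-3-methyl-1-[(triethylsilyl)oxy]pent-4-ene-2,3-diol
Conditions: TESCl (1.05 equiv), imidazole, CH2Cl2, −40 °C
Reagents that add atoms: chlorotriethylsilane CC[Si](Cl)(CC)CC
Why: Sterically controlled silylation should select the primary hydroxyl over the secondary and tertiary ones at low temperature.

Step 7
Reactants: 9 (2S,3R)-4-{[(4-methoxybenzyl)oxy]methyl}-3-methyl-1-[(triethylsilyl)oxy]pent-4-ene-2,3-diol
Product: 10 triethyl{[(4S,5R)-5-{3-[(4-methoxybenzyl)oxy]prop-1-en-2-yl}-2,2,5-trimethyl-1,3-dioxolan-4-yl]methoxy}silane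
Conditions: 2-methoxypropene, PPTS (cat.), CH2Cl2, 0 °C
Reagents that add atoms: 2-methoxypropene COC(C)=C
Why: Kinetic ketalization with the enol ether closes the only remaining 1,2-diol to the 7,8-dioxolane (C6 and C9 arms cis) without changing a stereocenter.

Step 8
Reactants: 10 triethyl{[(4S,5R)-5-{3-[(4-methoxybenzyl)oxy]prop-1-en-2-yl}-2,2,5-trimethyl-1,3-dioxolan-4-yl]methoxy}silane
Product: 11 (4R,5R)-5-{3-[(4-methoxybenzyl)oxy]prop-1-en-2-yl}-2,2,5-trimethyl-1,3-dioxolane-4-carbaldehyde
Conditions: (COCl)2, DMSO, CH2Cl2, −78 to −40 °C; then Et3N, −78 to 0 °C; crude aldehyde used at once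
Reagents that add atoms: none
Why: Direct Swern oxidation of a primary triethylsilyl ether (activated DMSO cleaves the Si–O bond in the flask) should give the α-alkoxy aldehyde without a separate desilylation, and the cold amine quench should leave C7 unepimerized.

Step 9
Reactants: 11 (4R,5R)-5-{3-[(4-methoxybenzyl)oxy]prop-1-en-2-yl}-2,2,5-trimethyl-1,3-dioxolane-4-carbaldehyde; 12 2-methylcyclohex-2-en-1-one
Product: 15 (5S,6R,7S,8R,9S,10R)-6α-hydroxy-7β,8β-(isopropylidenedioxy)-11-(4-methoxybenzyloxy)-12,13,14,15,16,18-hexanorclerodan-4-one, via tertiary C9 radical 13 (not isolated), via iron(III) enolate 14 (not isolated)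
Conditions: Fe(acac)3 (30 mol %), PhSiH3, EtOH/(CH2OH)2 5:1, 12 (3 equiv), rt
Reagents that add atoms: none
Why: An iron hydride formed from Fe(acac)3 and PhSiH3 transfers a hydrogen atom to the CH2 terminus of the 1,1-disubstituted alkene (creating Me20), the nucleophilic tertiary C9 radical 13 adds to the β-carbon C10 of enone 12, and Fe(II) reduces the α-keto radical to iron enolate 14, whose C5 attacks the tethered C6 aldehyde before it is protonated. The closest known reaction type is the iron-hydride radical–polar crossover annulation of alkene-tethered aldehydes with cyclic enones (Giese addition terminated by aldol). Ring B closes by a 6-(enolexo)-exo-trig aldol through a chair in which iron bridges the enolate and aldehyde oxygens. C9 is set by the adjacent fully substituted ketal carbon C8: the enone should bond to the radical face anti to ring carbon C7 and its cis formyl group, with the small new methyl tucked between the two ring bonds of C8 and the CH2OPMB arm anti to O8; C10 follows from the enone approaching with its substituted α-carbon turned away from C8 and the CH2OPMB arm over the ring, which puts H10 trans to Me20. C5 and C6 arise in the chair closure: C6 adds to the enolate face that keeps the C10–C9 bond equatorial (trans-decalin, Me19 axial and syn to Me20) with the aldehyde oxygen equatorial beside the enolate oxygen, giving the equatorial 6α-OH, which is also the thermodynamically preferred aldol. The step needs face selectivity at the C9 radical and the correct C9/C10 topicity; both rest only on C8 and the cis-fused ketal, the proposed transition-state model is not secure, and this is treated as the main risk below.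

Step 10
Reactants: 15 (5S,6R,7S,8R,9S,10R)-6α-hydroxy-7β,8β-(isopropylidenedioxy)-11-(4-methoxybenzyloxy)-12,13,14,15,16,18-hexanorclerodan-4-one
Product: 16 (5S,6R,7S,8R,9S,10R)-7β,8β-(isopropylidenedioxy)-11-(4-methoxybenzyloxy)-6α-(triethylsilyloxy)-12,13,14,15,16,18-hexanorclerodan-4-one
Conditions: TESOTf, 2,6-lutidine, CH2Cl2, −78 to 0 °C
Reagents that add atoms: triethylsilyl trifluoromethanesulfonate CC[Si](CC)(CC)OS(=O)(=O)C(F)(F)F
Why: Silylation of the hindered secondary alcohol with the silyl triflate and a non-nucleophilic base should protect the β-hydroxy ketone without retro-aldol cleavage.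

Step 11
Reactants: 16 (5S,6R,7S,8R,9S,10R)-7β,8β-(isopropylidenedioxy)-11-(4-methoxybenzyloxy)-6α-(triethylsilyloxy)-12,13,14,15,16,18-hexanorclerodan-4-one
Product: 18 (5S,6R,7S,8R,9S,10R)-7β,8β-(isopropylidenedioxy)-11-(4-methoxybenzyloxy)-6α-(triethylsilyloxy)-12,13,14,15,16,18-hexanorclerod-3-en-4-yl trifluoromethanesulfonate, via potassium enolate 17 (not isolated)
Conditions: KHMDS, THF, −78 °C; then PhNTf2, −78 to 0 °C
Reagents that add atoms: N-phenylbis(trifluoromethanesulfonimide) O=S(=O)(N(c1ccccc1)S(=O)(=O)C(F)(F)F)C(F)(F)F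
Why: Only C3 can be deprotonated because C5 is quaternary, so enolate O-triflation should give a single enol triflate.

Step 12
Reactants: 18 (5S,6R,7S,8R,9S,10R)-7β,8β-(isopropylidenedioxy)-11-(4-methoxybenzyloxy)-6α-(triethylsilyloxy)-12,13,14,15,16,18-hexanorclerod-3-en-4-yl trifluoromethanesulfonate
Product: 19 (5R,6R,7S,8R,9S,10S)-7β,8β-(isopropylidenedioxy)-11-(4-methoxybenzyloxy)-6α-(triethylsilyloxy)-12,13,14,15,16-pentanorclerod-3-ene
Conditions: MeMgBr, Fe(acac)3 (10 mol %), THF/NMP, −20 to 0 °C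
Reagents that add atoms: methylmagnesium bromide C[Mg]Br
Why: Iron-catalysed Kumada-type cross-coupling of an alkenyl triflate with the methyl Grignard reagent should install C18 with the double bond fixed at C3=C4.

Step 13
Reactants: 19 (5R,6R,7S,8R,9S,10S)-7β,8β-(isopropylidenedioxy)-11-(4-methoxybenzyloxy)-6α-(triethylsilyloxy)-12,13,14,15,16-pentanorclerod-3-ene
Product: 20 (5R,6R,7S,8R,9S,10S)-7β,8β-(isopropylidenedioxy)-6α-(triethylsilyloxy)-12,13,14,15,16-pentanorclerod-3-en-11-ol
Conditions: DDQ, CH2Cl2/pH 7 buffer, 0 °C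
Reagents that add atoms: none
Why: Oxidative cleavage of the p-methoxybenzyl ether with DDQ should leave the silyl ether, the ketal and the trisubstituted alkene untouched.

Step 14
Reactants: 20 (5R,6R,7S,8R,9S,10S)-7β,8β-(isopropylidenedioxy)-6α-(triethylsilyloxy)-12,13,14,15,16-pentanorclerod-3-en-11-ol
Product: 21 (5R,6R,7S,8R,9R,10S)-7β,8β-(isopropylidenedioxy)-6α-(triethylsilyloxy)-12,13,14,15,16-pentanorclerod-3-en-11-al
Conditions: DMP, pyridine, CH2Cl2, rt
Reagents that add atoms: none
Why: Dess–Martin oxidation of the neopentyl primary alcohol gives an aldehyde with no α-hydrogen, and with O8 tied up in the ketal no retro-aldol pathway is open.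

Step 15
Reactants: 21 (5R,6R,7S,8R,9R,10S)-7β,8β-(isopropylidenedioxy)-6α-(triethylsilyloxy)-12,13,14,15,16-pentanorclerod-3-en-11-al
Product: 22 (5R,6R,7S,8R,9R,10S)-7β,8β-(isopropylidenedioxy)-12-(4,4,5,5-tetramethyl-1,3,2-dioxaborolan-2-yl)-6α-(triethylsilyloxy)-13,14,15,16-tetranorcleroda-3,11E-diene
Conditions: Cl2CHBpin, CrCl2, LiI, THF, rt
Reagents that add atoms: 2-(dichloromethyl)-4,4,5,5-tetramethyl-1,3,2-dioxaborolane ClC(Cl)B1OC(C)(C)C(C)(C)O1
Why: Takai–Utimoto borylolefination (addition of a geminal dichromium reagent to the aldehyde, then elimination) should give the E-alkenylboronate and so set the 11E geometry.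

Step 16
Reactants: 22 (5R,6R,7S,8R,9R,10S)-7β,8β-(isopropylidenedioxy)-12-(4,4,5,5-tetramethyl-1,3,2-dioxaborolan-2-yl)-6α-(triethylsilyloxy)-13,14,15,16-tetranorcleroda-3,11E-diene; 23 4-bromofuran-2(5H)-one
Product: 24 (5R,6R,7S,8R,9R,10S)-7β,8β-(isopropylidenedioxy)-6α-(triethylsilyloxy)cleroda-3,11E,13-trien-15,16-olide
Conditions: PdCl2(PPh3)2 (5 mol %), KF, THF/H2O, 60 °C
Reagents that add atoms: none
Why: Suzuki–Miyaura coupling proceeds with retention of the alkene geometry, and fluoride activation is mild enough for the base-sensitive bromobutenolide.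

Step 17
Reactants: 24 (5R,6R,7S,8R,9R,10S)-7β,8β-(isopropylidenedioxy)-6α-(triethylsilyloxy)cleroda-3,11E,13-trien-15,16-olide
Product: 25 (5R,6R,7S,8R,9R,10S)-6α,7β,8β-trihydroxycleroda-3,11E,13-trien-15,16-olide
Conditions: 1 M HCl/THF 1:3, rt
Reagents that add atoms: none
Why: Acid hydrolysis should remove the triethylsilyl ether and the cis-fused acetonide in one operation, while the trisubstituted alkene and the dienyl butenolide tolerate dilute acid.

Step 18
Reactants: 25 (5R,6R,7S,8R,9R,10S)-6α,7β,8β-trihydroxycleroda-3,11E,13-trien-15,16-olide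
Product: 26 (5R,6R,7S,8R,9R,10S)-6α,7β-diacetoxy-8β-hydroxycleroda-3,11E,13-trien-15,16-olide
Conditions: Ac2O, pyridine, DMAP (cat.), CH2Cl2, rt
Reagents that add atoms: acetic anhydride CC(=O)OC(C)=O
Why: DMAP-catalysed acylation should esterify the two secondary hydroxyls, while the tertiary axial 8-OH next to quaternary C9 is not acetylated under these conditions.

**Compound list**
1 | 2-bromoprop-2-en-1-ol | OCC(Br)=C | starting material
2 | 1-{[(2-bromoprop-2-en-1-yl)oxy]methyl}-4-methoxybenzene | C=C(Br)COCc1ccc(OC)cc1 | intermediate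
3 | methyl (4S)-2,2-dimethyl-1,3-dioxolane-4-carboxylate | COC(=O)[C@@H]1COC(C)(C)O1 | starting material
4 | (4S)-N-methoxy-N,2,2-trimethyl-1,3-dioxolane-4-carboxamide | CON(C)C(=O)[C@@H]1COC(C)(C)O1 | intermediate
5 | 1-[(4S)-2,2-dimethyl-1,3-dioxolan-4-yl]ethan-1-one | CC(=O)[C@@H]1COC(C)(C)O1 | intermediate
6 | {3-[(4-methoxybenzyl)oxy]prop-1-en-2-yl}lithium (2-lithioallyl PMB ether) | [Li]C(=C)COCc1ccc(OC)cc1 | intermediate (not isolated)
7 | (2R)-2-[(4S)-2,2-dimethyl-1,3-dioxolan-4-yl]-3-{[(4-methoxybenzyl)oxy]methyl}but-3-en-2-ol | C[C@](O)([C@@H]1COC(C)(C)O1)C(=C)COCc1ccc(OC)cc1 | intermediate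
8 | (2S,3R)-4-{[(4-methoxybenzyl)oxy]methyl}-3-methylpent-4-ene-1,2,3-triol | OC[C@H](O)[C@](C)(O)C(=C)COCc1ccc(OC)cc1 | intermediate
9 | (2S,3R)-4-{[(4-methoxybenzyl)oxy]methyl}-3-methyl-1-[(triethylsilyl)oxy]pent-4-ene-2,3-diol | CC[Si](CC)(CC)OC[C@H](O)[C@](C)(O)C(=C)COCc1ccc(OC)cc1 | intermediate
10 | triethyl{[(4S,5R)-5-{3-[(4-methoxybenzyl)oxy]prop-1-en-2-yl}-2,2,5-trimethyl-1,3-dioxolan-4-yl]methoxy}silane | CC[Si](CC)(CC)OC[C@@H]1OC(C)(C)O[C@]1(C)C(=C)COCc1ccc(OC)cc1 | intermediate
11 | (4R,5R)-5-{3-[(4-methoxybenzyl)oxy]prop-1-en-2-yl}-2,2,5-trimethyl-1,3-dioxolane-4-carbaldehyde (C6 aldehyde, 7,8-acetonide, C9 methylidene) | O=C[C@@H]1OC(C)(C)O[C@]1(C)C(=C)COCc1ccc(OC)cc1 | intermediate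
12 | 2-methylcyclohex-2-en-1-one | CC1=CCCCC1=O | starting material
13 | tertiary C9 radical from 11 (hydrogen added to the methylidene carbon) | O=C[C@@H]1OC(C)(C)O[C@]1(C)[C](C)COCc1ccc(OC)cc1 | intermediate (not isolated)
14 | iron(III) C4-enolate of the C9–C10 adduct (drawn as the enolate anion) | O=C[C@@H]1OC(C)(C)O[C@]1(C)[C@](C)(COCc1ccc(OC)cc1)[C@H]1CCCC([O-])=C1C | intermediate (not isolated)
15 | (5S,6R,7S,8R,9S,10R)-6α-hydroxy-7β,8β-(isopropylidenedioxy)-11-(4-methoxybenzyloxy)-12,13,14,15,16,18-hexanorclerodan-4-one (trans-decalin; 5α-Me, 8α-Me, 9α-Me, 10β-H) | O[C@H]1[C@@H]2OC(C)(C)O[C@]2(C)[C@](C)(COCc3ccc(OC)cc3)[C@H]4CCCC(=O)[C@]14C | intermediate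
16 | 6-O-triethylsilyl ether of 15 | CC[Si](CC)(CC)O[C@H]1[C@@H]2OC(C)(C)O[C@]2(C)[C@](C)(COCc3ccc(OC)cc3)[C@H]4CCCC(=O)[C@]14C | intermediate
17 | potassium C3=C4 enolate of 16 | CC[Si](CC)(CC)O[C@H]1[C@@H]2OC(C)(C)O[C@]2(C)[C@](C)(COCc3ccc(OC)cc3)[C@H]4CCC=C([O-])[C@]14C.[K+] | intermediate (not isolated)
18 | C3-en-4-yl trifluoromethanesulfonate of 16 | CC[Si](CC)(CC)O[C@H]1[C@@H]2OC(C)(C)O[C@]2(C)[C@](C)(COCc3ccc(OC)cc3)[C@H]4CCC=C(OS(=O)(=O)C(F)(F)F)[C@]14C | intermediate
19 | (5R,6R,7S,8R,9S,10S)-7β,8β-(isopropylidenedioxy)-11-(4-methoxybenzyloxy)-6α-(triethylsilyloxy)-12,13,14,15,16-pentanorclerod-3-ene | CC[Si](CC)(CC)O[C@H]1[C@@H]2OC(C)(C)O[C@]2(C)[C@](C)(COCc3ccc(OC)cc3)[C@H]4CCC=C(C)[C@]14C | intermediate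
20 | (5R,6R,7S,8R,9S,10S)-7β,8β-(isopropylidenedioxy)-6α-(triethylsilyloxy)-12,13,14,15,16-pentanorclerod-3-en-11-ol | CC[Si](CC)(CC)O[C@H]1[C@@H]2OC(C)(C)O[C@]2(C)[C@](C)(CO)[C@H]3CCC=C(C)[C@]13C | intermediate
21 | (5R,6R,7S,8R,9R,10S)-7β,8β-(isopropylidenedioxy)-6α-(triethylsilyloxy)-12,13,14,15,16-pentanorclerod-3-en-11-al | CC[Si](CC)(CC)O[C@H]1[C@@H]2OC(C)(C)O[C@]2(C)[C@](C)(C=O)[C@H]3CCC=C(C)[C@]13C | intermediate
22 | (5R,6R,7S,8R,9R,10S)-7β,8β-(isopropylidenedioxy)-12-(pinacolatoboryl)-6α-(triethylsilyloxy)-13,14,15,16-tetranorcleroda-3,11E-diene | CC[Si](CC)(CC)O[C@H]1[C@@H]2OC(C)(C)O[C@]2(C)[C@](C)(/C=C/B3OC(C)(C)C(C)(C)O3)[C@H]4CCC=C(C)[C@]14C | intermediate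
23 | 4-bromofuran-2(5H)-one | O=C1C=C(Br)CO1 | starting material
24 | (5R,6R,7S,8R,9R,10S)-7β,8β-(isopropylidenedioxy)-6α-(triethylsilyloxy)cleroda-3,11E,13-trien-15,16-olide | CC[Si](CC)(CC)O[C@H]1[C@@H]2OC(C)(C)O[C@]2(C)[C@](C)(/C=C/C3=CC(=O)OC3)[C@H]4CCC=C(C)[C@]14C | intermediate
25 | (5R,6R,7S,8R,9R,10S)-6α,7β,8β-trihydroxycleroda-3,11E,13-trien-15,16-olide | O[C@H]1[C@H](O)[C@](C)(O)[C@](C)(/C=C/C2=CC(=O)OC2)[C@H]2CCC=C(C)[C@]12C | intermediate
26 | (5R,6R,7S,8R,9R,10S)-6α,7β-diacetoxy-8β-hydroxycleroda-3,11E,13-trien-15,16-olide (CNP0383656.1) | CC(=O)O[C@H]1[C@H](OC(C)=O)[C@](C)(O)[C@](C)(/C=C/C2=CC(=O)OC2)[C@H]2CCC=C(C)[C@]12C | target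

**Step count and risks**
Total step count: 18. Longest linear sequence: 17 steps (3 to 26, steps 2–18); step 1 is a one-step branch.

Steps most likely to fail:

1. Step 9. The intermolecular radical addition may show poor facial selectivity at C9 and the wrong C9/C10 topicity, because both rest only on C8 and the ketal and the transition-state model offered is not secure. The radical may also be reduced before it adds, the enolate may be protonated before the aldol, closure may give the cis-fused or 6-epi aldol, and C7 may epimerize in the aldehyde.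
   Fallback, setting out from 11: DDQ removes the PMB group and the freed 11-hydroxy aldehyde closes to the cis-fused bicyclic lactol F1. Under the same iron-hydride conditions the C9 radical of this lactol is endocyclic and shielded on one face by the isopropylidene ring, so enone 12 should add on the opposite, convex face, which is the face the target requires; the enolate is then simply protonated to give the keto lactol F2. Ring B is closed in a separate, thermodynamically controlled aldol step (K2CO3, MeOH) through the open hydroxy aldehyde to give the 6,11-diol F3. Selective p-methoxybenzylation of the primary 11-OH (PMB trichloroacetimidate, cat. La(OTf)3) comes back to the route at 15.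

2. Step 4. Addition to the ketone may proceed with low diastereoselectivity at C8 (competition of Felkin–Anh and chelated pathways), and the basic alkenyllithium may enolize the methyl ketone.
   Fallback, setting out from 2, with C7 and C8 set by reagent control: Stille coupling of 2 with (E)-3-(tributylstannyl)but-2-en-1-ol F4 (made by stannylcupration of but-2-yn-1-ol) gives the (E)-dienol F5. Sharpless asymmetric epoxidation with L-(+)-diethyl tartrate, which touches only the allylic alcohol alkene, gives the (2S,3S)-epoxy alcohol F6. Silylation with TESCl gives the epoxy silyl ether F7. Acetone with catalytic BF3·OEt2 converts the epoxide into the dioxolane with inversion at the tertiary allylic carbon C8 and comes back to the route at 10.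

3. Step 15. The chromium reagent may add only sluggishly to the neopentyl aldehyde flanked by two fully substituted carbons, and E selectivity may erode.
   Fallback, setting out from 21: homologation with the Ohira–Bestmann reagent (K2CO3, MeOH) gives the terminal alkyne F8. Hydroboration with pinacolborane catalysed by the Schwartz reagent (syn addition, boron at the terminus) comes back to the route at 22.

**Further compounds**
F1 | step 9 | cyclic hemiacetal (δ-lactol, anomeric mixture) of (4R,5R)-5-(3-hydroxyprop-1-en-2-yl)-2,2,5-trimethyl-1,3-dioxolane-4-carbaldehyde | OC1OCC(=C)[C@@]2(C)OC(C)(C)O[C@@H]12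
F2 | step 9 | keto lactol: adduct of F1 at C9 with C10 of 12 (C9 and C10 as in 15, C5 and C6 unassigned) | OC1OC[C@](C)([C@H]3CCCC(=O)C3C)[C@@]2(C)OC(C)(C)O[C@@H]12
F3 | step 9 | (5S,6R,7S,8R,9S,10R)-6α,11-dihydroxy-7β,8β-(isopropylidenedioxy)-12,13,14,15,16,18-hexanorclerodan-4-one | O[C@H]1[C@@H]2OC(C)(C)O[C@]2(C)[C@](C)(CO)[C@H]3CCCC(=O)[C@]13C
F4 | step 4 | (E)-3-(tributylstannyl)but-2-en-1-ol | OC/C=C(C)/[Sn](CCCC)(CCCC)CCCC
F5 | step 4 | (2E)-4-{[(4-methoxybenzyl)oxy]methyl}-3-methylpenta-2,4-dien-1-ol | OC/C=C(C)/C(=C)COCc1ccc(OC)cc1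
F6 | step 4 | [(2S,3S)-3-{3-[(4-methoxybenzyl)oxy]prop-1-en-2-yl}-3-methyloxiran-2-yl]methanol | OC[C@@H]1O[C@@]1(C)C(=C)COCc1ccc(OC)cc1
F7 | step 4 | triethyl{[(2S,3S)-3-{3-[(4-methoxybenzyl)oxy]prop-1-en-2-yl}-3-methyloxiran-2-yl]methoxy}silane | CC[Si](CC)(CC)OC[C@@H]1O[C@@]1(C)C(=C)COCc1ccc(OC)cc1
F8 | step 15 | (5R,6R,7S,8R,9S,10S)-7β,8β-(isopropylidenedioxy)-6α-(triethylsilyloxy)-13,14,15,16-tetranorclerod-3-en-11-yne | CC[Si](CC)(CC)O[C@H]1[C@@H]2OC(C)(C)O[C@]2(C)[C@](C)(C#C)[C@H]3CCC=C(C)[C@]13C
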